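**Direct plan and its weak steps**

A direct plan would take the trans-substituted cyclopentane from the chiral pool as dihydronepetalactone A1 and create the spiro carbon C5 by angular alkylation of its lactone enolate with an allylic bromide (→ A2). It would then unfold the lactone and lengthen the side chain to the keto aldehyde A3, close the cyclohexenone by aldol condensation (→ A4), acetylate, and reduce the ketone.
- The alkylation that creates the quaternary carbon would attack a fully substituted, neopentyl-type bicyclic enolate. Its facial outcome would rest on a small convex/concave bias, and O-alkylation or elimination of the bromide would compete.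
- The stretch from lactone to keto aldehyde (half-reduction, methoxymethylenation, sulfonylation, sp3–sp3 coupling of a separately built chain piece, enol-ether hydrolysis, ozonolysis) would spend about nine operations on redox and protecting-group changes that set no stereocentre.
- The acid hydrolysis that unmasks the aldehyde would do so beside a 1,1-disubstituted alkene (Prins or carbonyl-ene closure), and the ozonolysis after it would meet a free aldehyde and a free alcohol.

**Retrosynthetic overview of the new route**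

Numbering: spiro[4.5]decene C1 (side chain), C4 (methyl), C5 (spiro), C6–C10 (C7=C8, C9–OH); side chain C1' (acetate end) to C6'.
- The six-membered ring is made first, from an anisole by Birch reduction. The cyclopentane is closed last by forming C4–C5 in an iron-hydride hydrogen-atom-transfer radical spirocyclization onto the β-carbon C5 of the cyclohexenone (C5 is β to the C9 oxygen).
- The precursor comes linearly from (R)-β-citronellene: C6' from the chiral pool, C2' by directed asymmetric hydrogenation, then cross-metathesis, copper-catalysed asymmetric allylic arylation (C1) and a B-alkyl Suzuki coupling.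
- By design the quaternary carbon arises by radical addition to an sp2 carbon, not by enolate alkylation at a crowded angular position. The whole side chain is present from step 3, the enone comes from the arene, and no aldehyde ever sits beside a reactive alkene.

Key step: step 8

Remark on the chemistry: C8 of 14 and 15 (the methyl-bearing carbon next to the ketone) is carried as a mixture of epimers, because it becomes sp2 in step 9.

**Route**

Step 1
Reactants: 1 (R)-β-citronellene [(3R)-3,7-dimethylocta-1,6-diene]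
Product: 2 (2E,6R)-2,6-dimethylocta-2,7-dien-1-ol
Conditions: SeO2 (0.2 equiv), t-BuOOH (3 equiv), salicylic acid (0.1 equiv), CH2Cl2, rt
Reagents that add atoms: tert-butyl hydroperoxide, CC(C)(C)OO (oxygen relayed by the catalytic SeO2)
Why: Selenium dioxide allylic hydroxylation (ene reaction, then [2,3]-shift) should attack the electron-rich trisubstituted alkene at its (E)-methyl group and leave the vinyl group and the C6 stereocentre alone.

Step 2
Reactants: 2 (2E,6R)-2,6-dimethylocta-2,7-dien-1-ol
Product: 3 (2S,6R)-2,6-dimethyloct-7-en-1-ol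
Conditions: H2 (10 atm), Ru(OAc)2[(S)-BINAP] (1 mol %), MeOH, rt
Reagents that add atoms: none
Why: Hydroxyl-directed asymmetric hydrogenation of the allylic alcohol should set C2 by catalyst control [(S)-BINAP for 2S, by analogy with the facial rule for E-allylic alcohols], while the remote vinyl group has no directing group and should stay.

Step 3
Reactants: 3 (2S,6R)-2,6-dimethyloct-7-en-1-ol
Product: 4 {[(2S,6R)-2,6-dimethyloct-7-en-1-yl]oxy}triisopropylsilane
Conditions: TIPSCl, imidazole, CH2Cl2, rt
Reagents that add atoms: triisopropylsilyl chloride, CC(C)[Si](Cl)(C(C)C)C(C)C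
Why: Silylation of the only hydroxyl group gives an ether that should survive the Grignard, dissolving-metal, dilute-acid, radical and borane steps.

Step 4
Reactants: 4 {[(2S,6R)-2,6-dimethyloct-7-en-1-yl]oxy}triisopropylsilane; 5 (E)-1,4-dibromobut-2-ene
Product: 6 {[(2S,6R,7E)-9-bromo-2,6-dimethylnon-7-en-1-yl]oxy}triisopropylsilane
Conditions: second-generation Hoveyda–Grubbs catalyst (3 mol %), 5 (2 equiv), CH2Cl2, 40 °C
Reagents that add atoms: none
Why: Olefin cross-metathesis of the terminal alkene with a symmetrical allylic dibromide should give the E-allylic bromide without touching the stereocentre next to the alkene.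

Step 5
Reactants: 6 {[(2S,6R,7E)-9-bromo-2,6-dimethylnon-7-en-1-yl]oxy}triisopropylsilane; 7 4-bromo-2-methoxy-1-methylbenzene
Product: 9 triisopropyl{[(2S,6R,7R)-7-(3-methoxy-4-methylphenyl)-2,6-dimethylnon-8-en-1-yl]oxy}silane, via arylmagnesium bromide 8 (not isolated)
Conditions: 7, Mg, THF, rt; then 6, CuCl (5 mol %), chiral C2-symmetric 4,5-diphenylimidazolinium chloride as NHC precursor (6 mol %, antipode chosen for 7R), CH2Cl2, −78 °C
Reagents that add atoms: none
Why: Copper-catalysed asymmetric allylic arylation with an aryl Grignard reagent proceeds by anti-SN2' attack at the γ-carbon, so the aryl group ends on C7 (the future C1) and a terminal vinyl group appears; the chiral NHC–copper catalyst should set the new benzylic centre (7R) over the small bias of the neighbouring methyl-bearing carbon.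

Step 6
Reactants: 9 triisopropyl{[(2S,6R,7R)-7-(3-methoxy-4-methylphenyl)-2,6-dimethylnon-8-en-1-yl]oxy}silane; 10 bromoethene
Product: 12 triisopropyl{[(2S,6R,7R)-7-(3-methoxy-4-methylphenyl)-2,6-dimethylundec-10-en-1-yl]oxy}silane, via alkylborane 11 (not isolated)
Conditions: 9-BBN, THF, 0 °C → rt; then 10 (THF solution), Pd(dppf)Cl2 (5 mol %), aq. NaOH, THF, rt
Reagents that add atoms: none
Why: Anti-Markovnikov hydroboration of the only alkene followed by B-alkyl Suzuki–Miyaura coupling with vinyl bromide should lengthen the vinyl group to the but-3-enyl tether without touching the two adjacent stereocentres.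

Step 7
Reactants: 12 triisopropyl{[(2S,6R,7R)-7-(3-methoxy-4-methylphenyl)-2,6-dimethylundec-10-en-1-yl]oxy}silane
Product: 14 6-methyl-3-[(5R,6R,10S)-6,10-dimethyl-11-[(triisopropylsilyl)oxy]undec-1-en-5-yl]cyclohex-2-en-1-one (epimers at ring C6), via dihydroanisole 13 (not isolated)
Conditions: Li, NH3 (l), THF, t-BuOH, −78 → −33 °C; NH4Cl; then 0.5 M HCl, THF–H2O, 0 °C → rt
Reagents that add atoms: water, O
Why: Birch reduction of the anisole should give the 1-methoxycyclohexa-1,4-diene (methoxy and both alkyl groups stay on sp2 carbons), and acid hydrolysis with migration of the remaining ring alkene into conjugation should give the 3-substituted cyclohex-2-enone; the isolated terminal alkene and the silyl ether should survive.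

Step 8
Reactants: 14 6-methyl-3-[(5R,6R,10S)-6,10-dimethyl-11-[(triisopropylsilyl)oxy]undec-1-en-5-yl]cyclohex-2-en-1-one
Product: 15 triisopropyl{[(2S,6R)-6-[(1R,4S,5S)-4,8-dimethyl-9-oxospiro[4.5]decan-1-yl]-2-methylheptyl]oxy}silane (epimers at C8)
Conditions: Fe(acac)3 (0.5 equiv), PhSiH3 (3 equiv, slow addition), EtOH–ethylene glycol (5:1), 60 °C
Reagents that add atoms: none
Why: Hydrogen-atom transfer from an iron hydride to the terminal alkene gives the secondary C4 radical, which adds 5-exo-trig to the β-carbon C5 of the cyclohexenone; the α-keto radical is then reduced by divalent iron and protonated, so the C9 ketone is delivered directly. The closest known reaction type is the reductive olefin–enone coupling by metal-hydride hydrogen-atom transfer, including intramolecular cases that form quaternary carbons. The step closes the cyclopentane (C4–C5 bond, 5-exo-trig radical conjugate addition) and creates the spiro carbon on the pre-formed six-membered ring. C5 should be controlled by 1,3-allylic strain at C1: the C1–H bond eclipses the C5=C10 bond, the tether lies on one face and the branched side chain on the other, so that C6 ends up cis to the side chain and the carbonyl arm C10 trans to it. C4 should be controlled by the chair-like transition state of 5-exo radical cyclizations, in which the methyl group is pseudo-equatorial and ends up cis to C10 (1,5-cis rule), away from the pseudo-axial hydrogen on C6. The step needs cyclization to outrun simple reduction of the radical (secured by the fast 5-exo addition to an electron-poor alkene and slow silane addition) and Markovnikov hydrogen-atom transfer to the monosubstituted alkene, with the enone acting only as the radical acceptor.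

Step 9
Reactants: 15 triisopropyl{[(2S,6R)-6-[(1R,4S,5S)-4,8-dimethyl-9-oxospiro[4.5]decan-1-yl]-2-methylheptyl]oxy}silane
Product: 16 triisopropyl{[(2S,6R)-6-[(1R,4S,5S)-4,8-dimethyl-9-oxospiro[4.5]dec-7-en-1-yl]-2-methylheptyl]oxy}silane
Conditions: IBX (2.5 equiv), DMSO–toluene, 75 °C
Reagents that add atoms: none
Why: IBX dehydrogenation of the ketone through its enol can only introduce the C7=C8 double bond, because the other α-carbon (C10) is attached to the quaternary C5 and has no β-hydrogen; the epimeric C8 centre becomes sp2.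

Step 10
Reactants: 16 triisopropyl{[(2S,6R)-6-[(1R,4S,5S)-4,8-dimethyl-9-oxospiro[4.5]dec-7-en-1-yl]-2-methylheptyl]oxy}silane
Product: 17 triisopropyl{[(2S,6R)-6-[(1R,4S,5S,9S)-9-hydroxy-4,8-dimethylspiro[4.5]dec-7-en-1-yl]-2-methylheptyl]oxy}silane
Conditions: (R)-2-methyl-CBS-oxazaborolidine (20 mol %), catecholborane, toluene, −78 °C; MeOH, aq. NaOH
Reagents that add atoms: none
Why: Corey–Bakshi–Shibata 1,2-reduction under catalyst control, with the 2-methylalkenyl arm (C8) as the large and C10H2 as the small group, should give the 9S allylic alcohol from the (R)-catalyst.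

Step 11
Reactants: 17 triisopropyl{[(2S,6R)-6-[(1R,4S,5S,9S)-9-hydroxy-4,8-dimethylspiro[4.5]dec-7-en-1-yl]-2-methylheptyl]oxy}silane
Product: 18 (2S,6R)-6-[(1R,4S,5S,9S)-9-hydroxy-4,8-dimethylspiro[4.5]dec-7-en-1-yl]-2-methylheptan-1-ol
Conditions: TBAF, THF, rt
Reagents that add atoms: none
Why: Fluoride cleavage of the silyl ether under non-acidic conditions should leave the allylic alcohol untouched.

Step 12
Reactants: 18 (2S,6R)-6-[(1R,4S,5S,9S)-9-hydroxy-4,8-dimethylspiro[4.5]dec-7-en-1-yl]-2-methylheptan-1-ol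
Product: 19 (2S,6R)-6-[(1R,4S,5S,9S)-9-hydroxy-4,8-dimethylspiro[4.5]dec-7-en-1-yl]-2-methylheptyl acetate (CNP0304655.1)
Conditions: AcCl (1.05 equiv), 2,4,6-collidine, CH2Cl2, −78 °C
Reagents that add atoms: acetyl chloride, CC(Cl)=O
Why: Acylation with acetyl chloride and a hindered pyridine base at low temperature should be selective for the primary alcohol over the hindered secondary allylic alcohol.

**Compound list**

1 | (R)-β-citronellene [(3R)-3,7-dimethylocta-1,6-diene] | C=C[C@H](C)CCC=C(C)C | starting material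
2 | (2E,6R)-2,6-dimethylocta-2,7-dien-1-ol | C=C[C@H](C)CC/C=C(C)/CO | intermediate
3 | (2S,6R)-2,6-dimethyloct-7-en-1-ol | C=C[C@H](C)CCC[C@H](C)CO | intermediate
4 | {[(2S,6R)-2,6-dimethyloct-7-en-1-yl]oxy}triisopropylsilane | C=C[C@H](C)CCC[C@H](C)CO[Si](C(C)C)(C(C)C)C(C)C | intermediate
5 | (E)-1,4-dibromobut-2-ene | BrC/C=C/CBr | starting material
6 | {[(2S,6R,7E)-9-bromo-2,6-dimethylnon-7-en-1-yl]oxy}triisopropylsilane | BrC/C=C/[C@H](C)CCC[C@H](C)CO[Si](C(C)C)(C(C)C)C(C)C | intermediate
7 | 4-bromo-2-methoxy-1-methylbenzene | COc1cc(Br)ccc1C | starting material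
8 | (3-methoxy-4-methylphenyl)magnesium bromide | COc1cc([Mg]Br)ccc1C | intermediate (not isolated)
9 | triisopropyl{[(2S,6R,7R)-7-(3-methoxy-4-methylphenyl)-2,6-dimethylnon-8-en-1-yl]oxy}silane | CC(C)[Si](C(C)C)(C(C)C)OC[C@@H](C)CCC[C@@H](C)[C@H](c1ccc(C)c(OC)c1)C=C | intermediate
10 | bromoethene (vinyl bromide) | C=CBr | starting material
11 | 9-[(3R,4R,8S)-3-(3-methoxy-4-methylphenyl)-4,8-dimethyl-9-[(triisopropylsilyl)oxy]nonyl]-9-borabicyclo[3.3.1]nonane | CC(C)[Si](C(C)C)(C(C)C)OC[C@@H](C)CCC[C@@H](C)[C@H](c1ccc(C)c(OC)c1)CCB1C2CCCC1CCC2 | intermediate (not isolated)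
12 | triisopropyl{[(2S,6R,7R)-7-(3-methoxy-4-methylphenyl)-2,6-dimethylundec-10-en-1-yl]oxy}silane | CC(C)[Si](C(C)C)(C(C)C)OC[C@@H](C)CCC[C@@H](C)[C@H](c1ccc(C)c(OC)c1)CCC=C | intermediate
13 | triisopropyl{[(2S,6R,7R)-7-(5-methoxy-4-methylcyclohexa-1,4-dien-1-yl)-2,6-dimethylundec-10-en-1-yl]oxy}silane | CC(C)[Si](C(C)C)(C(C)C)OC[C@@H](C)CCC[C@@H](C)[C@H](C1=CCC(C)=C(OC)C1)CCC=C | intermediate (not isolated)
14 | 6-methyl-3-[(5R,6R,10S)-6,10-dimethyl-11-[(triisopropylsilyl)oxy]undec-1-en-5-yl]cyclohex-2-en-1-one (epimers at ring C6) | CC(C)[Si](C(C)C)(C(C)C)OC[C@@H](C)CCC[C@@H](C)[C@H](C1=CC(=O)C(C)CC1)CCC=C | intermediate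
15 | triisopropyl{[(2S,6R)-6-[(1R,4S,5S)-4,8-dimethyl-9-oxospiro[4.5]decan-1-yl]-2-methylheptyl]oxy}silane (epimers at C8) | CC(C)[Si](C(C)C)(C(C)C)OC[C@@H](C)CCC[C@@H](C)[C@H]1CC[C@H](C)[C@@]12CCC(C)C(=O)C2 | intermediate
16 | triisopropyl{[(2S,6R)-6-[(1R,4S,5S)-4,8-dimethyl-9-oxospiro[4.5]dec-7-en-1-yl]-2-methylheptyl]oxy}silane | CC(C)[Si](C(C)C)(C(C)C)OC[C@@H](C)CCC[C@@H](C)[C@H]1CC[C@H](C)[C@@]12CC=C(C)C(=O)C2 | intermediate
17 | triisopropyl{[(2S,6R)-6-[(1R,4S,5S,9S)-9-hydroxy-4,8-dimethylspiro[4.5]dec-7-en-1-yl]-2-methylheptyl]oxy}silane | CC(C)[Si](C(C)C)(C(C)C)OC[C@@H](C)CCC[C@@H](C)[C@H]1CC[C@H](C)[C@@]12CC=C(C)[C@@H](O)C2 | intermediate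
18 | (2S,6R)-6-[(1R,4S,5S,9S)-9-hydroxy-4,8-dimethylspiro[4.5]dec-7-en-1-yl]-2-methylheptan-1-ol | OC[C@@H](C)CCC[C@@H](C)[C@H]1CC[C@H](C)[C@@]12CC=C(C)[C@@H](O)C2 | intermediate
19 | (2S,6R)-6-[(1R,4S,5S,9S)-9-hydroxy-4,8-dimethylspiro[4.5]dec-7-en-1-yl]-2-methylheptyl acetate | CC(=O)OC[C@@H](C)CCC[C@@H](C)[C@H]1CC[C@H](C)[C@@]12CC=C(C)[C@@H](O)C2 | target

**Step count and risks**

Total step count: 12. Longest linear sequence: 12 (steps 1–12; 5, 7 and 10 are commercial inputs).

Steps most likely to fail:

1. Step 8. The C4 radical may be reduced before it cyclizes, and the 1,5-induction that places the C4 methyl group may be modest at 60 °C. The fallback uses a halide-based radical chain at low temperature and sets out from 12. Wacker oxidation (PdCl2, CuCl, O2, DMF–H2O) should give (5R,6R,10S)-5-(3-methoxy-4-methylphenyl)-6,10-dimethyl-11-[(triisopropylsilyl)oxy]undecan-2-one F1. Birch reduction (which also reduces the ketone) and acid hydrolysis should give 3-[(5R,6R,10S)-2-hydroxy-6,10-dimethyl-11-[(triisopropylsilyl)oxy]undecan-5-yl]-6-methylcyclohex-2-en-1-one F2. Iodination (I2, PPh3, imidazole) should give 3-[(5R,6R,10S)-2-iodo-6,10-dimethyl-11-[(triisopropylsilyl)oxy]undecan-5-yl]-6-methylcyclohex-2-en-1-one F3. Cyclization with Bu3SnH and Et3B/O2 in toluene at −78 °C comes back to the route at 15.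

2. Step 5. Direct SN2 attack at the bromide-bearing carbon may leak in, and the catalyst may discriminate the faces poorly next to the existing stereocentre. The fallback replaces the allylic substitution by a conjugate arylation and sets out from 4. Cross-metathesis with methyl acrylate should give methyl (2E,4R,8S)-4,8-dimethyl-9-[(triisopropylsilyl)oxy]non-2-enoate F4. Rhodium-catalysed 1,4-addition [Rh(acac)(C2H4)2, BINAP antipode chosen for 3R, dioxane–H2O] of (3-methoxy-4-methylphenyl)boronic acid F5 should give methyl (3R,4R,8S)-3-(3-methoxy-4-methylphenyl)-4,8-dimethyl-9-[(triisopropylsilyl)oxy]nonanoate F6. LiAlH4 should give (3R,4R,8S)-3-(3-methoxy-4-methylphenyl)-4,8-dimethyl-9-[(triisopropylsilyl)oxy]nonan-1-ol F7. Iodination should give {[(2S,6R,7R)-9-iodo-7-(3-methoxy-4-methylphenyl)-2,6-dimethylnonyl]oxy}triisopropylsilane F8. Coupling with vinylmagnesium bromide and catalytic CuI comes back to the route at 12.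

3. Step 2. Enantioface discrimination may be incomplete for a 2-methyl-substituted allylic alcohol, and the alkene may isomerise. The fallback moves the hydrogenation to the carboxylic acid, the best-precedented substrate class for an α-methyl centre, and sets out from 2. Oxidation [TEMPO, PhI(OAc)2, MeCN–H2O] should give (2E,6R)-2,6-dimethylocta-2,7-dienoic acid F9. Carboxylate-directed hydrogenation with Ru(OAc)2[(S)-H8-BINAP] should give (2S,6R)-2,6-dimethyloct-7-enoic acid F10. LiAlH4 reduction comes back to the route at 3.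

Further compounds
F1 | step 8 | (5R,6R,10S)-5-(3-methoxy-4-methylphenyl)-6,10-dimethyl-11-[(triisopropylsilyl)oxy]undecan-2-one | CC(C)[Si](C(C)C)(C(C)C)OC[C@@H](C)CCC[C@@H](C)[C@H](c1ccc(C)c(OC)c1)CCC(C)=O
F2 | step 8 | 3-[(5R,6R,10S)-2-hydroxy-6,10-dimethyl-11-[(triisopropylsilyl)oxy]undecan-5-yl]-6-methylcyclohex-2-en-1-one (epimers at the carbinol carbon and ring C6) | CC(C)[Si](C(C)C)(C(C)C)OC[C@@H](C)CCC[C@@H](C)[C@H](C1=CC(=O)C(C)CC1)CCC(C)O
F3 | step 8 | 3-[(5R,6R,10S)-2-iodo-6,10-dimethyl-11-[(triisopropylsilyl)oxy]undecan-5-yl]-6-methylcyclohex-2-en-1-one (epimers at the iodide carbon and ring C6) | CC(C)[Si](C(C)C)(C(C)C)OC[C@@H](C)CCC[C@@H](C)[C@H](C1=CC(=O)C(C)CC1)CCC(C)I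
F4 | step 5 | methyl (2E,4R,8S)-4,8-dimethyl-9-[(triisopropylsilyl)oxy]non-2-enoate | COC(=O)/C=C/[C@H](C)CCC[C@H](C)CO[Si](C(C)C)(C(C)C)C(C)C
F5 | step 5 | (3-methoxy-4-methylphenyl)boronic acid | COc1cc(B(O)O)ccc1C
F6 | step 5 | methyl (3R,4R,8S)-3-(3-methoxy-4-methylphenyl)-4,8-dimethyl-9-[(triisopropylsilyl)oxy]nonanoate | CC(C)[Si](C(C)C)(C(C)C)OC[C@@H](C)CCC[C@@H](C)[C@H](c1ccc(C)c(OC)c1)CC(=O)OC
F7 | step 5 | (3R,4R,8S)-3-(3-methoxy-4-methylphenyl)-4,8-dimethyl-9-[(triisopropylsilyl)oxy]nonan-1-ol | CC(C)[Si](C(C)C)(C(C)C)OC[C@@H](C)CCC[C@@H](C)[C@H](c1ccc(C)c(OC)c1)CCO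
F8 | step 5 | {[(2S,6R,7R)-9-iodo-7-(3-methoxy-4-methylphenyl)-2,6-dimethylnonyl]oxy}triisopropylsilane | CC(C)[Si](C(C)C)(C(C)C)OC[C@@H](C)CCC[C@@H](C)[C@H](c1ccc(C)c(OC)c1)CCI
F9 | step 2 | (2E,6R)-2,6-dimethylocta-2,7-dienoic acid | C=C[C@H](C)CC/C=C(C)/C(O)=O
F10 | step 2 | (2S,6R)-2,6-dimethyloct-7-enoic acid | C=C[C@H](C)CCC[C@H](C)C(O)=O
A1 | direct plan | (4S,4aR,7S,7aR)-dihydronepetalactone | O1C[C@@H](C)[C@H]2CC[C@H](C)[C@H]2C1=O
A2 | direct plan | (4S,4aR,7S,7aR)-4,7-dimethyl-7a-(2-methylidenebutyl)hexahydrocyclopenta[c]pyran-1(3H)-one | O1C[C@@H](C)[C@H]2CC[C@H](C)[C@@]2(CC(=C)CC)C1=O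
A3 | direct plan | 2-[(1S,2R,5S)-2-[(2R,6S)-7-hydroxy-6-methylheptan-2-yl]-5-methyl-1-(2-oxobutyl)cyclopentyl]acetaldehyde | OC[C@@H](C)CCC[C@@H](C)[C@H]1CC[C@H](C)[C@@]1(CC(=O)CC)CC=O
A4 | direct plan | (2S,6R)-6-[(1R,4S,5S)-4,8-dimethyl-9-oxospiro[4.5]dec-7-en-1-yl]-2-methylheptan-1-ol | OC[C@@H](C)CCC[C@@H](C)[C@H]1CC[C@H](C)[C@@]12CC=C(C)C(=O)C2
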